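Readings and results come from a simulation for substances that don't exist; the scatter is artificial.

- The leftover tells me most: in the midnight run target stops near 50.8%, and the other 49.2% of the starting material isn't recovered by the second enzyme portion.

| setting | midnight | dawn | dusk | oak | ash |
|---|---|---|---|---|---|
| starting material | 0.010 M | 0.010 M | 0.010 M | 0.010 M | 0.010 M |
| enzyme | 0.13 µM (in portions, 2) | 0.21 µM (in portions, 2) | 0.28 µM (in portions, 2) | 0.16 µM (in portions, 2) | 0.30 µM |
| remark | run made earlier; portions every 50 h | run made earlier; portions every 50 h | run made earlier; portions every 50 h | the portions of enzyme follow each other after 50 h, the first at the start | everything together at the start |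
| time |  |  |  | 4.0 d | 1.0 d |

| run | time / d | target / % |
|---|---|---|
| midnight | 0.833 | 40 |
| midnight | 1.67 | 50 |
| midnight | 2.50 | 53 |
| midnight | 3.00 | 49 |
| midnight | 4.00 | 51 |
| dawn | 0.833 | 59 |
| dawn | 1.67 | 63 |
| dawn | 2.50 | 63 |
| dawn | 3.00 | 62 |
| dawn | 4.00 | 62 |
| dusk | 0.833 | 68 |
| dusk | 1.67 | 67 |
| dusk | 2.50 | 65 |
| dusk | 3.00 | 66 |
| dusk | 4.00 | 67 |

(scatter of a reading: 1.5 percentage points)

- which one finishes higher in amount of target, in percent of the starting material charged ("neither" within 2 percentage points) (oak / ash / neither)
- amount of target at the end, in percent of the starting material charged, oak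
- amount of target at the end, in percent of the starting material charged, ash



- Ash looks nearly like dusk, 0.30 µM of enzyme against 0.28 µM. But dusk already reads flat at 0.833 d, earlier than its second portion at 50 h, so dusk ends on its first portion, 0.140 µM, while ash has twice that at work from the start.
- My rule holds for [starting material] = 0.010 M: starting material goes to target or elsewhere, so I take target over non-target on the plateau and divide by [enzyme] in the first portion.
- Dawn reads 62.5% and dusk 66.2%, so the runs read 15.9 µM⁻¹, 15.9 µM⁻¹ and 14.0 µM⁻¹. I carry their mean, 15.2 µM⁻¹, the plateau odds per unit of early enzyme, a selectivity factor read from the readings.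
- Midnight is flat by 1.67 d, earlier than the second portion at 50 h, and oak's first portion, 0.0800 µM, is larger than midnight's, so I count that portion: odds 1.22, target 55.0%.
- Ash gets odds 4.57, target 82.1%, though this reaches beyond the enzyme levels read so far. Its 1.0 d is longer than dusk needed. I commit to ash higher.
- The forecast also picks ash, but with oak 56% and ash 68%, the latter lower than mine, seeing “a cap near 67, possibly an equilibrium”.
- The flasks give 56.0% for oak and 80.1% for ash, so ash ends higher.

    starting material + enzyme → target + enzyme, rate k1*[starting material]*[enzyme]/(1 + ([starting material]/Km1) + ([starting material]/Ksi1)^2) (4.50 mM, 5.60 mM, k = 2.20 × 10⁶ M⁻¹ h⁻¹)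
    2 starting material → homo dimer (k = 3.00 M⁻¹ h⁻¹)
    starting material → uncatalysed product (k = 0.0200 h⁻¹)

- The main reason ash ends short of the whole charge is the path from two starting material to homo dimer: with that path taken away, ash ends at 91.4% instead of 80.1%, which is 57% of what is missing. In oak, hardly any starting material, 0.0237%, stands at 2.08 d, just before the second portion, and target reads 56.0% there and 56.0% at the end.
- A neighbour of oak has 4.0 × 10⁻⁸ M of enzyme: its first portion, 0.0200 µM, gives odds 0.305, so target 23.4%. The computed flask ends at 29.1%, above that figure.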